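The route disconnects both aryl bonds of C1', the methine that sits on ring A next to a phenolic oxygen and also carries benzofuran C2 and the C2'–C3' glycol. C1' is treated as the carbonyl carbon of (S)-glyceraldehyde acetonide: in one flask the magnesium phenoxide of 3,5-dimethoxyphenol attacks it through its ortho carbon, the benzylic oxygen is expelled as a carbonate to give an ortho-quinone methide, and a 4,6-dimethoxybenzofuran-2-yl Grignard reagent adds to the methide carbon. This forms ring A–C1' and C1'–C2 and sets C1' under control of the chiral-pool centre C2'. The precursors are the phenol, the aldehyde and the C2-metallated benzofuran; acylation and deprotection follow.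

Key step: step 4

Remark on the chemistry: ring A is drawn acylated at the free position next to the acetoxy-bearing carbon; acylation at the other free ring A position would lead to the same target after deprotection. The alkene geometry of the ortho-quinone methide is left unassigned.

Step 1
Reactants: 1 (R)-solketal
Product: 2 (S)-2,3-O-isopropylideneglyceraldehyde
Conditions: (COCl)2, DMSO, CH2Cl2, −78 °C; i-Pr2NEt, −78 → 0 °C; used at once as a cold CH2Cl2 solution
Reagents that add atoms: none
Why: Swern oxidation turns the primary alcohol into the aldehyde under cold, non-aqueous conditions that spare the acetonide and the α-stereocentre (the descriptor changes from R to S only because the priorities change).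

Step 2
Reactants: 3 3,5-dimethoxyphenol; 4 bromoacetaldehyde diethyl acetal
Product: 5 1-(2,2-diethoxyethoxy)-3,5-dimethoxybenzene
Conditions: K2CO3, KI (cat.), DMF, 130 °C
Reagents that add atoms: none
Why: Williamson ether synthesis, in which the phenoxide displaces the primary bromide of the base-stable acetal.

Step 3
Reactants: 5 1-(2,2-diethoxyethoxy)-3,5-dimethoxybenzene
Product: 6 4,6-dimethoxybenzofuran
Conditions: polyphosphoric acid, toluene, 90 °C, high dilution
Reagents that add atoms: none
Why: Acid-mediated cyclodehydration (intramolecular Friedel–Crafts attack of an ortho carbon on the oxocarbenium ion of the acetal, then loss of ethanol) should give the benzofuran, and since both ortho positions are equivalent only the 4,6-dimethoxy isomer can form.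

Step 4
Reactants: 3 3,5-dimethoxyphenol; 2 (S)-2,3-O-isopropylideneglyceraldehyde; 6 4,6-dimethoxybenzofuran
Product: 13 2-{(S)-(4,6-dimethoxybenzofuran-2-yl)[(4R)-2,2-dimethyl-1,3-dioxolan-4-yl]methyl}-3,5-dimethoxyphenol, via bromomagnesium 3,5-dimethoxyphenoxide 7 (not isolated), via ortho-hydroxyalkyl adduct 8 (not isolated), via benzylic tert-butyl carbonate 9 (not isolated), via ortho-quinone methide 10 (not isolated), via 2-lithio-4,6-dimethoxybenzofuran 11 (not isolated), via 4,6-dimethoxybenzofuran-2-ylmagnesium bromide 12 (not isolated)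
Conditions: 3, EtMgBr (1.0 equiv), Et2O, 0 °C, then solvent exchange to CH2Cl2; 2 (0.95 equiv), 0 °C → rt; t-BuMgCl (1.0 equiv), THF, −78 °C; Boc2O (1.05 equiv), −78 °C; then 12 (1.5 equiv, from 6, n-BuLi, THF, −78 °C, then MgBr2·OEt2), −78 → 0 °C; aq. NH4Cl
Reagents that add atoms: none
Why: Phenoxide 7 holds the aldehyde on magnesium and delivers its ortho carbon to the carbonyl through a six-membered chelate in the non-coordinating solvent; t-BuMgCl then removes the remaining hydroxyl proton of 8 so that no acid is left to quench 12, Boc2O acylates the benzylic alkoxide, the phenoxide of 9 expels tert-butyl carbonate to give methide 10, and 12 adds at C1' with re-aromatisation. The closest known reaction types are the ortho-specific hydroxyalkylation of magnesium phenoxides with glyceraldehyde acetonide and the carbonate-triggered generation of ortho-quinone methides with 1,4-addition of Grignard reagents, here run one after the other in one flask. No ring is closed. C2' is carried over unchanged from 2, and C1' is set by 1,2-induction from C2': allylic strain against the oxygen flanking the methide holds C2'–H in the methide plane, the dioxolane oxygen and C3' then lie on opposite faces, and 12 is expected to enter anti to the bulkier C3' methylene, along the face of the dioxolane oxygen that can also bind its magnesium, which gives the 1'S,2'R (syn) product, as in syn-selective additions to Z-configured dioxolanyl enoates. This sense has to be checked on 13, because attack anti to the C–O bond would give the C1' epimer. The step needs ortho-regioselectivity, secured by magnesium chelation, 1,4- over 1,2-addition, secured by the gain of aromaticity, and protection of 12 from Boc2O, secured by adding 12 only after the carbonate has formed.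

Step 5
Reactants: 13 2-{(S)-(4,6-dimethoxybenzofuran-2-yl)[(4R)-2,2-dimethyl-1,3-dioxolan-4-yl]methyl}-3,5-dimethoxyphenol
Product: 14 (2R,3S)-3-(4,6-dimethoxybenzofuran-2-yl)-3-(2-hydroxy-4,6-dimethoxyphenyl)propane-1,2-diol
Conditions: AcOH/H2O 4:1, 40 °C
Reagents that add atoms: none
Why: Acid-catalysed hydrolysis of the terminal acetonide should proceed in warm aqueous acetic acid, which is too weak to protonate the electron-rich rings and so leaves the C1' diarylmethine and both stereocentres untouched.

Step 6
Reactants: 14 (2R,3S)-3-(4,6-dimethoxybenzofuran-2-yl)-3-(2-hydroxy-4,6-dimethoxyphenyl)propane-1,2-diol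
Product: 15 (2R,3S)-3-(2-acetoxy-4,6-dimethoxyphenyl)-3-(4,6-dimethoxybenzofuran-2-yl)propane-1,2-diyl diacetate
Conditions: Ac2O, pyridine, DMAP (cat.), CH2Cl2, rt
Reagents that add atoms: acetic anhydride, CC(=O)OC(C)=O
Why: DMAP-catalysed acetylation masks the three hydroxyl groups as esters that tolerate a Lewis acid, and the aryl acetate also lowers the tendency of ring A to undergo acid-induced cleavage at C1'.

Step 7
Reactants: 15 (2R,3S)-3-(2-acetoxy-4,6-dimethoxyphenyl)-3-(4,6-dimethoxybenzofuran-2-yl)propane-1,2-diyl diacetate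
Product: 16 (2R,3S)-3-[2-acetoxy-4,6-dimethoxy-3-(3-methylbutanoyl)phenyl]-3-[4,6-dimethoxy-7-(3-methylbutanoyl)benzofuran-2-yl]propane-1,2-diyl diacetate
Conditions: 3-methylbutanoyl chloride (2.5 equiv), SnCl4 (4 equiv), CH2Cl2, −20 → 0 °C
Reagents that add atoms: 3-methylbutanoyl chloride, CC(C)CC(Cl)=O
Why: Twofold Friedel–Crafts acylation, in which each acylium ion should attack the free position that is ortho to one methoxy group and para to the other (C3 of ring A, C7 of the benzofuran), the doubly flanked C5 positions and the non-activated furan C3 being less reactive and each ring being deactivated after one acylation.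

Step 8
Reactants: 16 (2R,3S)-3-[2-acetoxy-4,6-dimethoxy-3-(3-methylbutanoyl)phenyl]-3-[4,6-dimethoxy-7-(3-methylbutanoyl)benzofuran-2-yl]propane-1,2-diyl diacetate
Product: 17 1-{3-[(1S,2R)-1-[4,6-dimethoxy-7-(3-methylbutanoyl)benzofuran-2-yl]-2,3-dihydroxypropyl]-2-hydroxy-4,6-dimethoxyphenyl}-3-methylbutan-1-one
Conditions: K2CO3 (0.5 equiv), MeOH, rt; AcOH to pH 5
Reagents that add atoms: none
Why: Base-catalysed transesterification (methanolysis) should remove the aryl and alkyl acetates without touching the ketones, the methyl ethers or the non-enolisable C1' centre.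

Step 9
Reactants: 17 1-{3-[(1S,2R)-1-[4,6-dimethoxy-7-(3-methylbutanoyl)benzofuran-2-yl]-2,3-dihydroxypropyl]-2-hydroxy-4,6-dimethoxyphenyl}-3-methylbutan-1-one
Product: 18 1-{3-[(1S,2R)-1-[4,6-dihydroxy-7-(3-methylbutanoyl)benzofuran-2-yl]-2,3-dihydroxypropyl]-2,4,6-trihydroxyphenyl}-3-methylbutan-1-one (CNP0169876.1)
Conditions: BBr3 (12 equiv), CH2Cl2, −78 °C → rt; then H2O, 0 °C
Reagents that add atoms: none
Why: Lewis-acid ether cleavage, in which BBr3 binds each methoxy oxygen and bromide removes the methyl group, the two ethers ortho to a ketone going first through chelation and the two para ethers on warming, while the diol should be held as a cyclic borate that is hydrolysed on work-up.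

Compound list
1 | (R)-solketal, (4R)-2,2-dimethyl-1,3-dioxolane-4-methanol | OC[C@@H]1COC(C)(C)O1 | starting material
2 | (S)-2,3-O-isopropylideneglyceraldehyde, (4S)-2,2-dimethyl-1,3-dioxolane-4-carbaldehyde | O=C[C@@H]1COC(C)(C)O1 | intermediate
3 | 3,5-dimethoxyphenol | COc1cc(O)cc(OC)c1 | starting material
4 | bromoacetaldehyde diethyl acetal | CCOC(CBr)OCC | starting material
5 | 1-(2,2-diethoxyethoxy)-3,5-dimethoxybenzene | CCOC(COc1cc(OC)cc(OC)c1)OCC | intermediate
6 | 4,6-dimethoxybenzofuran | COc1cc(OC)c2ccoc2c1 | intermediate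
7 | bromomagnesium 3,5-dimethoxyphenoxide | COc1cc(O[Mg]Br)cc(OC)c1 | intermediate
8 | 2-{hydroxy[(4S)-2,2-dimethyl-1,3-dioxolan-4-yl]methyl}-3,5-dimethoxyphenol (C1' epimers; present as its halomagnesium salt, neutral form drawn) | COc1cc(O)c(C(O)[C@@H]2COC(C)(C)O2)c(OC)c1 | intermediate
9 | tert-butyl (2-hydroxy-4,6-dimethoxyphenyl)[(4S)-2,2-dimethyl-1,3-dioxolan-4-yl]methyl carbonate (C1' epimers; present as its magnesium phenoxide, neutral form drawn) | COc1cc(O)c(C(OC(=O)OC(C)(C)C)[C@@H]2COC(C)(C)O2)c(OC)c1 | intermediate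
10 | 6-{[(4R)-2,2-dimethyl-1,3-dioxolan-4-yl]methylidene}-3,5-dimethoxycyclohexa-2,4-dien-1-one (alkene geometry unassigned) | COC1=CC(=O)C(=C[C@@H]2COC(C)(C)O2)C(OC)=C1 | intermediate
11 | 2-lithio-4,6-dimethoxybenzofuran | COc1cc(OC)c2cc([Li])oc2c1 | intermediate
12 | 4,6-dimethoxybenzofuran-2-ylmagnesium bromide | COc1cc(OC)c2cc([Mg]Br)oc2c1 | intermediate
13 | 2-{(S)-(4,6-dimethoxybenzofuran-2-yl)[(4R)-2,2-dimethyl-1,3-dioxolan-4-yl]methyl}-3,5-dimethoxyphenol | COc1cc(O)c(c(OC)c1)[C@H](c1cc2c(OC)cc(OC)cc2o1)[C@@H]1COC(C)(C)O1 | intermediate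
14 | (2R,3S)-3-(4,6-dimethoxybenzofuran-2-yl)-3-(2-hydroxy-4,6-dimethoxyphenyl)propane-1,2-diol | COc1cc(O)c(c(OC)c1)[C@H](c1cc2c(OC)cc(OC)cc2o1)[C@@H](O)CO | intermediate
15 | (2R,3S)-3-(2-acetoxy-4,6-dimethoxyphenyl)-3-(4,6-dimethoxybenzofuran-2-yl)propane-1,2-diyl diacetate | COc1cc(OC(C)=O)c(c(OC)c1)[C@H](c1cc2c(OC)cc(OC)cc2o1)[C@@H](OC(C)=O)COC(C)=O | intermediate
16 | (2R,3S)-3-[2-acetoxy-4,6-dimethoxy-3-(3-methylbutanoyl)phenyl]-3-[4,6-dimethoxy-7-(3-methylbutanoyl)benzofuran-2-yl]propane-1,2-diyl diacetate | CC(C)CC(=O)c1c(OC)cc(OC)c(c1OC(C)=O)[C@H](c1cc2c(OC)cc(OC)c(C(=O)CC(C)C)c2o1)[C@@H](OC(C)=O)COC(C)=O | intermediate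
17 | 1-{3-[(1S,2R)-1-[4,6-dimethoxy-7-(3-methylbutanoyl)benzofuran-2-yl]-2,3-dihydroxypropyl]-2-hydroxy-4,6-dimethoxyphenyl}-3-methylbutan-1-one | CC(C)CC(=O)c1c(OC)cc(OC)c(c1O)[C@H](c1cc2c(OC)cc(OC)c(C(=O)CC(C)C)c2o1)[C@@H](O)CO | intermediate
18 | 1-{3-[(1S,2R)-1-[4,6-dihydroxy-7-(3-methylbutanoyl)benzofuran-2-yl]-2,3-dihydroxypropyl]-2,4,6-trihydroxyphenyl}-3-methylbutan-1-one | CC(C)CC(=O)c1c(O)cc(O)c([C@H](c2cc3c(O)cc(O)c(C(=O)CC(C)C)c3o2)[C@@H](O)CO)c1O | target

Total step count: 9. Longest linear sequence: 8 steps (3 → 5 → 6 → 13 → 14 → 15 → 16 → 17 → 18).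

Steps most likely to fail

Step 4. The addition of 12 to methide 10 may show poor or inverted facial selectivity and give the C1' epimer. In addition, 12 may be lost to residual Boc2O, and 10 may be consumed by a second phenoxide. Fallback: the roles of the two arenes are reversed, setting out from 6, 2 and 3 and returning at 13. Lithiated 6 (n-BuLi, THF, −78 °C) is added to 2 to give the carbinol (4,6-dimethoxybenzofuran-2-yl)[(4S)-2,2-dimethyl-1,3-dioxolan-4-yl]methanol F1 as an epimer mixture. Acetylation (Ac2O, pyridine) gives its acetate F2. F2 is then treated with phenoxide 7 in CH2Cl2 (−40 → 0 °C), where magnesium pulls off the acetate and the benzofuranyl-stabilised cation is captured by the ortho carbon of ring A (ortho-selective Friedel–Crafts alkylation of a magnesium phenoxide), giving 13. Ring A is now the incoming group and the benzofuran the in-plane one, so the same facial bias of the dioxolane would lead to the opposite C1' configuration, and no Boc2O is present.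

Step 7. Acylation may go to the furan C3 or to C5 of the benzofuran in place of C7, the second acylation may stall, or the Lewis acid may cleave the molecule at C1'. Fallback: the acyl groups are built from formyl groups, setting out from 13 and returning at 18. O-Methylation of the ring A phenol (MeI, K2CO3, acetone) gives the pentamethyl ether 2-{(S)-[(4R)-2,2-dimethyl-1,3-dioxolan-4-yl](2,4,6-trimethoxyphenyl)methyl}-4,6-dimethoxybenzofuran F3, whose ring A has two equivalent free positions. Vilsmeier–Haack formylation (POCl3, DMF, 0 °C → rt; aq. NaOAc) is mild enough to spare the acetonide and is expected to prefer C7 of a 4,6-dimethoxybenzofuran; it should give the ring A C3, benzofuran C7 dialdehyde F4. Addition of i-BuMgBr with CeCl3 (THF, −78 °C) gives the bis-carbinol F5, and oxidation (MnO2, CH2Cl2) gives the diketone acetonide F6. BBr3 (CH2Cl2, −78 °C → rt) then removes the acetonide together with the five methyl ethers to give 18.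

Step 9. The two ethers para to the ketones may cleave incompletely, or prolonged exposure to BBr3 may turn the C2' and C3' hydroxyl groups into bromides or let a neighbouring phenol capture them. Fallback: ether cleavage is run before ester removal, setting out from 16 and returning at 18. Treatment of 16 with BCl3 and n-Bu4NI (CH2Cl2, −78 → 0 °C) cleaves the four methyl ethers while the three hydroxyl groups stay masked, giving the tetraphenol triacetate (2R,3S)-3-[2-acetoxy-4,6-dihydroxy-3-(3-methylbutanoyl)phenyl]-3-[4,6-dihydroxy-7-(3-methylbutanoyl)benzofuran-2-yl]propane-1,2-diyl diacetate F7. Acid methanolysis (HCl in MeOH from AcCl, rt) then frees the hydroxyl groups to give 18.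

Further compounds
F1 | step 4 | (4,6-dimethoxybenzofuran-2-yl)[(4S)-2,2-dimethyl-1,3-dioxolan-4-yl]methanol (carbinol epimers) | COc1cc(OC)c2cc(C(O)[C@@H]3COC(C)(C)O3)oc2c1
F2 | step 4 | (4,6-dimethoxybenzofuran-2-yl)[(4S)-2,2-dimethyl-1,3-dioxolan-4-yl]methyl acetate (epimers) | COc1cc(OC)c2cc(C(OC(C)=O)[C@@H]3COC(C)(C)O3)oc2c1
F3 | step 7 | 2-{(S)-[(4R)-2,2-dimethyl-1,3-dioxolan-4-yl](2,4,6-trimethoxyphenyl)methyl}-4,6-dimethoxybenzofuran | COc1cc(OC)c(c(OC)c1)[C@H](c1cc2c(OC)cc(OC)cc2o1)[C@@H]1COC(C)(C)O1
F4 | step 7 | 2-{(S)-[(4R)-2,2-dimethyl-1,3-dioxolan-4-yl](3-formyl-2,4,6-trimethoxyphenyl)methyl}-4,6-dimethoxybenzofuran-7-carbaldehyde | O=Cc1c(OC)cc(OC)c(c1OC)[C@H](c1cc2c(OC)cc(OC)c(C=O)c2o1)[C@@H]1COC(C)(C)O1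
F5 | step 7 | bis(1-hydroxy-3-methylbutyl) analogue of F4 (carbinol epimers) | CC(C)CC(O)c1c(OC)cc(OC)c(c1OC)[C@H](c1cc2c(OC)cc(OC)c(C(O)CC(C)C)c2o1)[C@@H]1COC(C)(C)O1
F6 | step 7 | 1-{3-[(S)-[(4R)-2,2-dimethyl-1,3-dioxolan-4-yl][4,6-dimethoxy-7-(3-methylbutanoyl)benzofuran-2-yl]methyl]-2,4,6-trimethoxyphenyl}-3-methylbutan-1-one | CC(C)CC(=O)c1c(OC)cc(OC)c(c1OC)[C@H](c1cc2c(OC)cc(OC)c(C(=O)CC(C)C)c2o1)[C@@H]1COC(C)(C)O1
F7 | step 9 | (2R,3S)-3-[2-acetoxy-4,6-dihydroxy-3-(3-methylbutanoyl)phenyl]-3-[4,6-dihydroxy-7-(3-methylbutanoyl)benzofuran-2-yl]propane-1,2-diyl diacetate | CC(C)CC(=O)c1c(O)cc(O)c(c1OC(C)=O)[C@H](c1cc2c(O)cc(O)c(C(=O)CC(C)C)c2o1)[C@@H](OC(C)=O)COC(C)=O
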